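**Retrosynthetic overview**

- Metachromin C is a 2‑hydroxy‑5‑methoxy‑1,4‑benzoquinone whose C3 carries an (E)‑allylic chain ending in a (1R,2S)‑1,2,3‑trimethylcyclohex‑3‑enyl ring. The quinone ring is built last, by closing its C1–C2 bond (the carbonyl carbon next to the ring CH and the hydroxyl‑bearing carbon) in a strain‑releasing cyclobutenone ring expansion.
- Enabling feature: ring atoms C1(=O)–C6H=C5(OMe)–C4(=O) are the four carbons of 3‑methoxycyclobutenedione (methyl semisquarate), and C3(chain)=C2(OH) is a 2‑silyloxyvinyl unit, i.e. the α‑ and carbonyl carbons of an aldehyde. Ring opening to a dienylketene and 6π closure then joins C1 to C2.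
- Disconnections: C3–C4 (β‑silyloxyvinyllithium + semisquarate carbonyl); enol ether ⇒ α‑bromo aldehyde; chain C–C bond at the (E)‑olefin by B‑alkyl Suzuki–Miyaura coupling; vinyl ⇐ aldehyde; cyclohexene ⇐ Diels–Alder.
- Ring order: cyclohexene ring first (catalytic asymmetric Diels–Alder, sets both stereocentres); cyclobutenone ring taken from dimethyl squarate; quinone ring last.

Key step: step 10

Remark on the chemistry: the sense of induction in step 1 is assigned from the usual model for 2‑substituted acroleins on cationic oxazaborolidines and has not been derived independently; both catalyst antipodes are equally available, so the one that delivers (1S,2R)‑3 is used. Commercial 3‑methylpenta‑1,3‑diene is an E/Z mixture, of which only the E isomer should react.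

**Step 1**
Reactants: 1 (E)-3-methylpenta-1,3-diene; 2 methacrolein
Product: 3 (1S,2R)-1,2,3-trimethylcyclohex-3-ene-1-carbaldehyde
Conditions: 1 (3 equiv), (S)-o-tolyl-oxazaborolidinium triflimide [from (S)-α,α-diphenylprolinol, o-TolB(OH)2 and Tf2NH] (15 mol %), CH2Cl2, −78 °C
Reagents that add atoms: none
Why: Enantioselective Lewis-acid-catalysed Diels–Alder reaction of a 2-substituted acrolein, in which the terminal methyl of the diene directs "ortho" bonding to the enal α-carbon, the formyl-endo transition state places CHO cis to the C2 methyl, and the catalyst aryl group shields one enal face and so fixes the absolute configuration of both stereocentres at once.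

**Step 2**
Reactants: 3 (1S,2R)-1,2,3-trimethylcyclohex-3-ene-1-carbaldehyde
Product: 4 (5R,6R)-5-ethenyl-1,5,6-trimethylcyclohex-1-ene
Conditions: Ph3PCH3Br, KOtBu, THF, 0 °C to reflux
Reagents that add atoms: methyltriphenylphosphonium bromide, C[P+](c1ccccc1)(c1ccccc1)c1ccccc1.[Br-]
Why: Wittig methylenation of a non-enolisable α-quaternary aldehyde, which cannot epimerise, so both stereocentres are carried through unchanged (the descriptor change is formal).

**Step 3**
Reactants: 5 hex-4-yn-1-ol
Product: 7 (E)-5-iodohex-4-en-1-ol, via alkenylzirconocene chloride 6 (not isolated)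
Conditions: Cp2Zr(H)Cl (2.5 equiv), THF, 50 °C; then I2, 0 °C; 1 M HCl work-up
Reagents that add atoms: iodine, II
Why: Syn hydrozirconation of a 2-alkyne (the first equivalent is consumed by the hydroxyl) equilibrates zirconium to the less hindered methyl-bearing carbon, and iodinolysis with retention should give the (E)-2-iodoalkene that fixes the side-chain olefin geometry.

**Step 4**
Reactants: 4 (5R,6R)-5-ethenyl-1,5,6-trimethylcyclohex-1-ene; 7 (E)-5-iodohex-4-en-1-ol
Product: 9 (4E)-5-methyl-7-[(1R,2S)-1,2,3-trimethylcyclohex-3-en-1-yl]hept-4-en-1-ol, via B-alkyl-9-BBN borane 8 (not isolated)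
Conditions: 9-BBN, THF, rt; then 7, PdCl2(dppf) (5 mol %), AsPh3, Cs2CO3, DMF/H2O, rt
Reagents that add atoms: none
Why: Anti-Markovnikov hydroboration of the monosubstituted vinyl group (the trisubstituted ring olefin is inert to 9-BBN) followed by B-alkyl Suzuki–Miyaura coupling, which proceeds with retention at the alkenyl iodide and so should deliver the (E)-trisubstituted olefin.

**Step 5**
Reactants: 9 (4E)-5-methyl-7-[(1R,2S)-1,2,3-trimethylcyclohex-3-en-1-yl]hept-4-en-1-ol
Product: 10 (4E)-5-methyl-7-[(1R,2S)-1,2,3-trimethylcyclohex-3-en-1-yl]hept-4-enal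
Conditions: TEMPO (10 mol %), PhI(OAc)2, CH2Cl2, rt
Reagents that add atoms: none
Why: TEMPO/PhI(OAc)2 oxidation of a primary alcohol stops at the aldehyde and leaves both trisubstituted olefins untouched.

**Step 6**
Reactants: 10 (4E)-5-methyl-7-[(1R,2S)-1,2,3-trimethylcyclohex-3-en-1-yl]hept-4-enal
Product: 11 (4E)-2-bromo-5-methyl-7-[(1R,2S)-1,2,3-trimethylcyclohex-3-en-1-yl]hept-4-enal (both C2 epimers)
Conditions: pyrrolidine (20 mol %), PhCO2H (20 mol %), 4,4-dibromo-2,6-di-tert-butylcyclohexa-2,5-dien-1-one (1.05 equiv), CH2Cl2, −40 °C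
Reagents that add atoms: 4,4-dibromo-2,6-di-tert-butylcyclohexa-2,5-dien-1-one, CC(C)(C)C1=CC(Br)(Br)C=C(C(C)(C)C)C1=O
Why: Enamine-catalysed α-bromination, in which the transient enamine is far more nucleophilic toward the mild bromine donor than the trisubstituted olefins; the new α-stereocentre is not controlled and is erased in step 7.

**Step 7**
Reactants: 11 (4E)-2-bromo-5-methyl-7-[(1R,2S)-1,2,3-trimethylcyclohex-3-en-1-yl]hept-4-enal
Product: 12 {[(1Z,4E)-2-bromo-5-methyl-7-[(1R,2S)-1,2,3-trimethylcyclohex-3-en-1-yl]hepta-1,4-dien-1-yl]oxy}tri(propan-2-yl)silane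
Conditions: TIPSOTf, Et3N, CH2Cl2, −78 to 0 °C
Reagents that add atoms: triisopropylsilyl trifluoromethanesulfonate, CC(C)[Si](OS(=O)(=O)C(F)(F)F)(C(C)C)C(C)C
Why: Soft enolisation (O-silylation, then α-deprotonation, faster than loss of HBr) should give the bromo enol silyl ether, with the isomer having bromine cis to oxygen expected to predominate; the sp3 bromide centre becomes sp2.

**Step 8**
Reactants: 13 dimethyl squarate
Product: 15 3-methoxycyclobut-3-ene-1,2-dione, via 4-hydroxy-2,3-dimethoxycyclobut-2-en-1-one 14 (not isolated)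
Conditions: LiAlH(OtBu)3, THF, −78 °C; then 6 M HCl, CH2Cl2, rt
Reagents that add atoms: none
Why: Selective 1,2-reduction of one squarate carbonyl and acid-induced loss of methanol from the resulting hydroxy enol ether is the standard access to semisquarate esters.

**Step 9**
Reactants: 12 {[(1Z,4E)-2-bromo-5-methyl-7-[(1R,2S)-1,2,3-trimethylcyclohex-3-en-1-yl]hepta-1,4-dien-1-yl]oxy}tri(propan-2-yl)silane; 15 3-methoxycyclobut-3-ene-1,2-dione
Product: 17 4-hydroxy-3-methoxy-4-[(1Z,4E)-5-methyl-1-{[tri(propan-2-yl)silyl]oxy}-7-[(1R,2S)-1,2,3-trimethylcyclohex-3-en-1-yl]hepta-1,4-dien-2-yl]cyclobut-2-en-1-one (both C4 epimers), via β-silyloxyvinyllithium 16 (not isolated)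
Conditions: t-BuLi (2.0 equiv), Et2O, −78 °C; then 15, THF, −78 °C; aq NH4Cl at −78 °C
Reagents that add atoms: none
Why: Bromine–lithium exchange should give a β-silyloxyvinyllithium (configurationally stable at −78 °C with lithium cis to oxygen) that adds 1,2 to the ketone-like carbonyl of the cyclobutenedione (the one next to the methoxy-bearing carbon, the other being a vinylogous ester); the new carbinol centre is uncontrolled and is destroyed in step 10.

**Step 10**
Reactants: 17 4-hydroxy-3-methoxy-4-[(1Z,4E)-5-methyl-1-{[tri(propan-2-yl)silyl]oxy}-7-[(1R,2S)-1,2,3-trimethylcyclohex-3-en-1-yl]hepta-1,4-dien-2-yl]cyclobut-2-en-1-one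
Product: 20 5-methoxy-3-[(2E)-3-methyl-5-[(1R,2S)-1,2,3-trimethylcyclohex-3-en-1-yl]pent-2-en-1-yl]-2-{[tri(propan-2-yl)silyl]oxy}benzene-1,4-diol, via dienylketene 18 (not isolated), via cyclohexadienone 19 (not isolated)
Conditions: degassed toluene (0.01 M), 110 °C, Ar; concentrated under Ar and used crude
Reagents that add atoms: none
Why: Heating opens the strained cyclobutenone by conrotatory 4π electrocyclic ring opening (release of the four-ring strain is the driving force) to dienylketene 18, the donor hydroxyl on C4 rotating outward so that the silyloxyvinyl group is turned inward, next to the ketene. Thermally allowed disrotatory 6π electrocyclisation then joins the ketene carbon (the future C1 carbonyl) to the silyloxy-bearing vinyl carbon (the future C2), closing the six-membered ring as cyclohexadienone 19, which enolises at once to the aromatic hydroquinone 20. The closest known reaction type is the Moore rearrangement of 4-alkenyl-4-hydroxycyclobutenones derived from squarate esters, applied here to a 2-silyloxyvinyl substituent. The ring closure is a pericyclic 6π closure of a cis-dienylketene rather than a polar exo or endo cyclisation, and the only stereocentre it creates (C6 of 19) is lost on aromatisation, as is the carbinol centre of 17. The step needs torquoselectivity (hydroxyl out, vinyl in; otherwise the hydroxyl would trap the ketene as a furanone), which the strongly donating C4 oxygen secures, and it has no regiochemical choice because the substituents of all six ring carbons are already fixed in 17. In one operation it should build the fully substituted, tetra-oxygenated ring with the complete side chain in place.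

**Step 11**
Reactants: 20 5-methoxy-3-[(2E)-3-methyl-5-[(1R,2S)-1,2,3-trimethylcyclohex-3-en-1-yl]pent-2-en-1-yl]-2-{[tri(propan-2-yl)silyl]oxy}benzene-1,4-diol
Product: 22 metachromin C, via silyloxyquinone 21 (not isolated)
Conditions: Ag2O, Et2O, rt; then TBAF/AcOH (1:1), THF, 0 °C
Reagents that add atoms: none
Why: Ag2O should oxidise the hydroquinone to the quinone, whose silyl vinylogous ester is then cleaved by buffered fluoride to the hydroxyquinone without touching the methyl vinylogous ester or the olefins.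

**Compound list**

1 | (E)-3-methylpenta-1,3-diene | C=C/C(C)=C/C | starting material
2 | methacrolein (2-methylprop-2-enal) | CC(=C)C=O | starting material
3 | (1S,2R)-1,2,3-trimethylcyclohex-3-ene-1-carbaldehyde | O=C[C@@]1(C)CCC=C(C)[C@H]1C | intermediate
4 | (5R,6R)-5-ethenyl-1,5,6-trimethylcyclohex-1-ene (vinyl cis to the neighbouring ring methyl) | C=C[C@@]1(C)CCC=C(C)[C@H]1C | intermediate
5 | hex-4-yn-1-ol | CC#CCCCO | starting material
6 | (E)-alkenylzirconocene chloride from 5 (Zr on C5, hydroxyl as zirconocene alkoxide) | C/C(=C\CCCO[Zr](Cl)(C1C=CC=C1)C1C=CC=C1)[Zr](Cl)(C1C=CC=C1)C1C=CC=C1 | intermediate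
7 | (E)-5-iodohex-4-en-1-ol | C/C(I)=C\CCCO | intermediate
8 | 9-{2-[(1S,2S)-1,2,3-trimethylcyclohex-3-en-1-yl]ethyl}-9-borabicyclo[3.3.1]nonane (ring configuration as in 4; descriptor change formal) | B1(CC[C@@]2(C)CCC=C(C)[C@H]2C)C3CCCC1CCC3 | intermediate
9 | (4E)-5-methyl-7-[(1R,2S)-1,2,3-trimethylcyclohex-3-en-1-yl]hept-4-en-1-ol | OCCC/C=C(\C)CC[C@@]1(C)CCC=C(C)[C@H]1C | intermediate
10 | (4E)-5-methyl-7-[(1R,2S)-1,2,3-trimethylcyclohex-3-en-1-yl]hept-4-enal | O=CCC/C=C(\C)CC[C@@]1(C)CCC=C(C)[C@H]1C | intermediate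
11 | (4E)-2-bromo-5-methyl-7-[(1R,2S)-1,2,3-trimethylcyclohex-3-en-1-yl]hept-4-enal (both C2 epimers) | O=CC(Br)C/C=C(\C)CC[C@@]1(C)CCC=C(C)[C@H]1C | intermediate
12 | {[(1Z,4E)-2-bromo-5-methyl-7-[(1R,2S)-1,2,3-trimethylcyclohex-3-en-1-yl]hepta-1,4-dien-1-yl]oxy}tri(propan-2-yl)silane | Br/C(C/C=C(\C)CC[C@@]1(C)CCC=C(C)[C@H]1C)=C\O[Si](C(C)C)(C(C)C)C(C)C | intermediate
13 | dimethyl squarate (3,4-dimethoxycyclobut-3-ene-1,2-dione) | COC1=C(OC)C(=O)C1=O | starting material
14 | 4-hydroxy-2,3-dimethoxycyclobut-2-en-1-one | COC1=C(OC)C(=O)C1O | intermediate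
15 | 3-methoxycyclobut-3-ene-1,2-dione (methyl semisquarate) | COC1=CC(=O)C1=O | intermediate
16 | vinyllithium from 12 (Li in place of Br, cis to the silyloxy group) | [Li]/C(C/C=C(\C)CC[C@@]1(C)CCC=C(C)[C@H]1C)=C\O[Si](C(C)C)(C(C)C)C(C)C | intermediate
17 | 4-hydroxy-3-methoxy-4-[(1Z,4E)-5-methyl-1-{[tri(propan-2-yl)silyl]oxy}-7-[(1R,2S)-1,2,3-trimethylcyclohex-3-en-1-yl]hepta-1,4-dien-2-yl]cyclobut-2-en-1-one (both C4 epimers) | COC1=CC(=O)C1(O)/C(C/C=C(\C)CC[C@@]2(C)CCC=C(C)[C@H]2C)=C\O[Si](C(C)C)(C(C)C)C(C)C | intermediate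
18 | dienylketene from 17 (ketene CH=C=O, then C(OMe)=C(OH), then the silyloxyvinyl unit cis to the ketene) | O=C=C/C(OC)=C(O)\C(C/C=C(\C)CC[C@@]1(C)CCC=C(C)[C@H]1C)=C/O[Si](C(C)C)(C(C)C)C(C)C | intermediate
19 | 4-hydroxy-3-methoxy-5-(side chain)-6-{[tri(propan-2-yl)silyl]oxy}cyclohexa-2,4-dien-1-one (C6 epimers) | COC1=CC(=O)C(O[Si](C(C)C)(C(C)C)C(C)C)C(C/C=C(\C)CC[C@@]2(C)CCC=C(C)[C@H]2C)=C1O | intermediate
20 | 5-methoxy-3-[(2E)-3-methyl-5-[(1R,2S)-1,2,3-trimethylcyclohex-3-en-1-yl]pent-2-en-1-yl]-2-{[tri(propan-2-yl)silyl]oxy}benzene-1,4-diol | COc1cc(O)c(O[Si](C(C)C)(C(C)C)C(C)C)c(C/C=C(\C)CC[C@@]2(C)CCC=C(C)[C@H]2C)c1O | intermediate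
21 | 5-methoxy-3-[(2E)-3-methyl-5-[(1R,2S)-1,2,3-trimethylcyclohex-3-en-1-yl]pent-2-en-1-yl]-2-{[tri(propan-2-yl)silyl]oxy}cyclohexa-2,5-diene-1,4-dione | COC1=CC(=O)C(O[Si](C(C)C)(C(C)C)C(C)C)=C(C/C=C(\C)CC[C@@]2(C)CCC=C(C)[C@H]2C)C1=O | intermediate
22 | metachromin C, 2-hydroxy-5-methoxy-3-[(2E)-3-methyl-5-[(1R,2S)-1,2,3-trimethylcyclohex-3-en-1-yl]pent-2-en-1-yl]cyclohexa-2,5-diene-1,4-dione | COC1=CC(=O)C(O)=C(C/C=C(\C)CC[C@@]2(C)CCC=C(C)[C@H]2C)C1=O | target

**Step count and risks**

Total step count: 11. Longest linear sequence: 9 steps (1, 2, 4, 5, 6, 7, 9, 10, 11); steps 3 and 8 prepare the two side fragments.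

Steps most likely to fail:

1. Step 9. What may go wrong:
   - β-elimination of silanolate from the vinyllithium (fast if lithium is trans to oxygen, so any E-bromide must be removed beforehand);
   - migration of the silyl group from oxygen to carbon or to the new alkoxide;
   - proton transfer from the doubly allylic CH2;
   - attack at the vinylogous-ester carbonyl.

   Fallback, setting out from 10 and coming back at 17. Aldehyde 10 is converted (TIPSOTf, Et3N) into its enol silyl ether tri(propan-2-yl){[(1Z,4E)-5-methyl-7-[(1R,2S)-1,2,3-trimethylcyclohex-3-en-1-yl]hepta-1,4-dien-1-yl]oxy}silane F1. A Mukaiyama aldol addition of F1 to 15 (TiCl4, CH2Cl2, −78 °C) forms the same C–C bond without any organolithium and should give, after aqueous work-up, the β-hydroxy aldehyde 2-(1-hydroxy-2-methoxy-4-oxocyclobut-2-en-1-yl)-(4E)-5-methyl-7-[(1R,2S)-1,2,3-trimethylcyclohex-3-en-1-yl]hept-4-enal F2. Soft enolisation of the aldehyde (TIPSOTf 1.0 equiv, Et3N, −78 °C; the hindered tertiary hydroxyl should stay free) gives 17, possibly with its enol ether geometrical isomer, the (1E)-isomer of 17 F3; both converge in step 10. This path also bypasses steps 6 and 7.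

2. Step 1. What may go wrong:
   - bonding at the wrong diene terminus, because the internal methyl opposes the directing effect of the terminal one;
   - competition of the formyl-exo transition state, which would give the C2 epimer;
   - incomplete facial selection;
   - acid-induced oligomerisation of the diene.

   Fallback, setting out from 1 and coming back at 3. A Diels–Alder reaction of 1 with acrolein under iminium catalysis by a chiral 5-benzyl-2,2,3-trimethylimidazolidin-4-one hydrochloride (enantiomer chosen for the required sense) is used instead, since endo and facial control are more dependable for an α-unsubstituted enal. It should give (1S,2S)-2,3-dimethylcyclohex-3-ene-1-carbaldehyde F4, whose C1 configuration is irrelevant. Deprotonation with KOtBu and C-methylation with MeI anti to the neighbouring C2 methyl group then sets the quaternary centre by substrate control and gives 3.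

3. Step 10. What may go wrong:
   - transfer of the silyl group from the enol ether to the tertiary hydroxyl before ring opening, leaving an aldehyde that cannot cyclise;
   - capture of the ketene by the hydroxyl (furanone formation) if torquoselectivity is eroded;
   - loss of the enol silyl ether through adventitious acid.

   Fallback, setting out from 4 and coming back at 22; the aromatic ring is bought instead of built.
   - Borane 8 from 4 is coupled (PdCl2(dppf), AsPh3, Cs2CO3) with (E)-3-iodobut-2-en-1-ol to give (2E)-3-methyl-5-[(1R,2S)-1,2,3-trimethylcyclohex-3-en-1-yl]pent-2-en-1-ol F5.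
   - CBr4/PPh3 converts F5 into (2E)-1-bromo-3-methyl-5-[(1R,2S)-1,2,3-trimethylcyclohex-3-en-1-yl]pent-2-ene F6.
   - 1,2,4,5-Tetramethoxybenzene is lithiated (n-BuLi, THF, 0 °C) to (2,3,5,6-tetramethoxyphenyl)lithium F7, which is alkylated with F6 (CuBr·SMe2 cat.) to 1,2,4,5-tetramethoxy-3-[(2E)-3-methyl-5-[(1R,2S)-1,2,3-trimethylcyclohex-3-en-1-yl]pent-2-en-1-yl]benzene F8.
   - Oxidative demethylation with (NH4)2Ce(NO3)6 in MeCN/H2O at 0 °C should give 2,5-dimethoxy-3-[(2E)-3-methyl-5-[(1R,2S)-1,2,3-trimethylcyclohex-3-en-1-yl]pent-2-en-1-yl]cyclohexa-2,5-diene-1,4-dione F9.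
   - Monohydrolysis with KOH in MeOH/H2O gives 22. Hydrolysis is expected at the methoxy group flanked by the alkyl chain, which is twisted out of conjugation; this regioselectivity is the uncertain point of the fallback, and the isomer would be separated if it forms.

Further compounds
F1 | step 9 | tri(propan-2-yl){[(1Z,4E)-5-methyl-7-[(1R,2S)-1,2,3-trimethylcyclohex-3-en-1-yl]hepta-1,4-dien-1-yl]oxy}silane | CC(C)[Si](O/C=C\C/C=C(\C)CC[C@@]1(C)CCC=C(C)[C@H]1C)(C(C)C)C(C)C
F2 | step 9 | 2-(1-hydroxy-2-methoxy-4-oxocyclobut-2-en-1-yl)-(4E)-5-methyl-7-[(1R,2S)-1,2,3-trimethylcyclohex-3-en-1-yl]hept-4-enal | O=CC(C/C=C(\C)CC[C@@]1(C)CCC=C(C)[C@H]1C)C1(O)C(OC)=CC1=O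
F3 | step 9 | (1E)-isomer of 17 | COC1=CC(=O)C1(O)/C(C/C=C(\C)CC[C@@]2(C)CCC=C(C)[C@H]2C)=C/O[Si](C(C)C)(C(C)C)C(C)C
F4 | step 1 | (1S,2S)-2,3-dimethylcyclohex-3-ene-1-carbaldehyde | O=C[C@H]1CCC=C(C)[C@H]1C
F5 | step 10 | (2E)-3-methyl-5-[(1R,2S)-1,2,3-trimethylcyclohex-3-en-1-yl]pent-2-en-1-ol | OC/C=C(\C)CC[C@@]1(C)CCC=C(C)[C@H]1C
F6 | step 10 | (2E)-1-bromo-3-methyl-5-[(1R,2S)-1,2,3-trimethylcyclohex-3-en-1-yl]pent-2-ene | BrC/C=C(\C)CC[C@@]1(C)CCC=C(C)[C@H]1C
F7 | step 10 | (2,3,5,6-tetramethoxyphenyl)lithium | [Li]c1c(OC)c(OC)cc(OC)c1OC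
F8 | step 10 | 1,2,4,5-tetramethoxy-3-[(2E)-3-methyl-5-[(1R,2S)-1,2,3-trimethylcyclohex-3-en-1-yl]pent-2-en-1-yl]benzene | COc1cc(OC)c(OC)c(C/C=C(\C)CC[C@@]2(C)CCC=C(C)[C@H]2C)c1OC
F9 | step 10 | 2,5-dimethoxy-3-[(2E)-3-methyl-5-[(1R,2S)-1,2,3-trimethylcyclohex-3-en-1-yl]pent-2-en-1-yl]cyclohexa-2,5-diene-1,4-dione | COC1=CC(=O)C(OC)=C(C/C=C(\C)CC[C@@]2(C)CCC=C(C)[C@H]2C)C1=O
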